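## Structural features

The target is an oxepane numbered O1, C2, C3, C4, C5, C6, C7. C2 is a quaternary ether carbon that carries a methyl group and, through C1'', a 5-hydroxy-4,8-dimethylnon-7-enyl chain. C3 carries an acetate, C6 an exocyclic trisubstituted double bond to C1'H–C2'H2OAc, and C7 is a methylene that is both allylic and bound to O1. The four stereocentres form two isolated pairs: C2 (S) and C3 (R) are neighbours in the ring, with the C3 oxygen cis to the C2 methyl group; C4'' (R, methyl) and C5'' (R, free hydroxyl) are neighbours in the chain and syn. Three methylene groups separate the pairs, so neither can control the other. The exocyclic alkene has fixed geometry (6E): C2' lies on the side of C5 and away from C7. Fragile points are the primary allylic acetate (ionisable, open to SN2' attack), a secondary acetate beside a free secondary alcohol (three oxygens that must stay distinguishable to the end), and two trisubstituted alkenes that must survive every reduction. The real difficulties are the seven-membered ring with a fully substituted ether carbon, the alkene geometry, and the union of the two remote stereo-pairs. The key step exploits that C5 is allylic to C6=C1' and C4 is alpha to C3: with C3 as a ketone whose other alpha carbon (C2) is quaternary, only C4 can be enolised, so C4–C5 can be closed by enolate alkylation of a primary allylic bromide.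

## Logic of the disconnections

42 to 41 and 40: the acyl C–O bond at C2' is cut first, then the Si–O bond. The primary allylic acetate is the most labile group, so it is made last and never meets an organometallic reagent. The demand is that acylation of 41 selects the primary allylic hydroxyl over the C5'' hydroxyl.

40 to 38 and 39: C6''–C7'' is cut. This turns the homoallylic alcohol into a terminal epoxide and an alkenyl nucleophile. The reason is specific: a chain fragment holding both the terminal vinyl group needed for metathesis and the trisubstituted alkene would be a 1,6-diene and would close to a cyclopentene faster than it cross-couples. With this cut the trisubstituted alkene is absent during metathesis, and the C5'' hydroxyl is born free without a protecting group. The demand is that epoxide opening outruns attack on the C3 acetate.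

38 to 37 to 28 and 36: C2''–C3'' is cut as an alkene (cross-metathesis, then saturation). The cut separates the two stereo-pairs into fragments made independently, and the allyl group on C2 is the handle. The demand is a reduction that distinguishes a 1,2-disubstituted alkene from a trisubstituted one.

28 to 27 to 26: the C3 acetate and the C3–H bond are removed, tracing C3 to a ketone. The hydride must enter cis to the allyl group, against any small substrate bias, so the forward step needs reagent control and must spare the terminal alkene.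

26 to 24 (through 25): C4–C5 is cut, which opens the ring. The acyclic precursor has one enolisable position and one primary allylic bromide; its alkene geometry is already fixed and C2 is the only stereocentre. The demands are C- over O-alkylation, direct over allyl-transposed substitution, and cyclisation over oligomerisation.

24 to 23, 22, 21, 19 and 20, 18, 17: the C5–Br bond is traced to a silyl-masked hydroxyl, and C3–C4 is cut (addition of 20 to aldehyde 19). The ketone is assembled only after the ether is in place, because an alpha-hydroxy ketone alkoxide would not tolerate etherification. The demand is orthogonality of three oxygen protecting groups.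

17 to 15 and 10: O1–C7 is cut. The tertiary alkoxide of 15 attacks the primary allylic bromide 10 by SN2, so the geometry of 10 is transferred unchanged. The primary oxygen of 15 carries a PMB group and not a silyl group, because a silyl group could migrate to the neighbouring tertiary alkoxide and divert the alkylation.

15 to 13 and 14, and 13 to 11: C1''–C2'' is cut (epoxide opening at the unsubstituted carbon). C2 is bought from the chiral pool: the R configuration of 11 maps onto S at C2 in every later compound, because the spatial arrangement is never touched and only the CIP ranks change.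

10 to 9, 8, 7, and 7 to 5 and 6, then 5 to 4, 2 and 1: C5–C6 is cut (sp2–sp3 coupling with retention), then H and I are removed from across the alkyne. A hydroxyl-directed trans-hydroalumination places iodine on C6 cis to C2', so the alkene geometry is defined by a five-membered metallacycle. The three oxygens arrive at different times and are therefore differentiated without any selective protection.

36 to 34, 33, and 33 to 29 and 30: the epoxide C–O bond is traced to a 1,2-diol and C4''–C5'' is cut (crotylboration). The syn C4''/C5'' pair comes from one reagent-controlled step. The demand is a Z-crotyl reagent of the correct antipode.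

## Other disconnections considered

Alternative 1: The ring bond C5=C6 and the exocyclic C1'=C2' are cut together. The oxepane is traced to the cyclic 1,3-diene A1, and A1 to the acyclic enyne A2, in which C3 carries an allyl group and O1 a propargyl group. In the forward direction RuCl2(=CHPh)(H2IMes)(PCy3), the second-generation Grubbs catalyst, under ethene would convert A2 into A1 by exo ring-closing enyne metathesis. A 1,4-hydroboration of the diene (pinacolborane, Ni(cod)2/PCy3) and oxidation would then put hydrogen on C5 and oxygen on C2', leaving C6=C1' with C5 and C2' cis (allylic alcohol A3).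
- In favour: the ring and the whole exocyclic unit come from one catalytic step, and the geometry follows from the cisoid diene. C2 and C3 could be set together by one asymmetric dihydroxylation. In step count this plan is the better one, since it needs no counterpart of the seven-step bromide 10.
- Against: A2 carries the full side chain, so the catalyst meets an alkyne and three alkenes. Seven-membered enyne closure is slower than five- or six-membered closure and competes with intermolecular pathways. The alkene geometry would rest on the regio- and 1,4-selectivity of one late catalytic step on a 2-substituted cyclic diene.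
- Comparison: both plans close the ring away from the stereocentres and create none in the closure (equal). Mechanistically the chosen plan forms one sigma bond by SN2 on a substrate whose geometry was fixed early and is carried through stereospecific steps. It is longer, but each geometric element can be checked at a cheap stage.

Alternative 2: O1–C2 and O1–C7 are cut, that is, the ring oxygen is excised. The lactone A4 is traced to the cyclohexanone A5, itself available by desymmetrising reduction of the diketone A6. In the forward direction a Baeyer–Villiger oxidation with bis(trimethylsilyl) peroxide, SnCl4 and trans-cyclohexane-1,2-diamine (a peracid-free system that should spare the allyl group) would insert oxygen next to quaternary C2 with retention.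
- In favour: A6 is cheap and symmetrical, and one reduction would set C2 and C3 together. On the ring stereocentres this alternative is the equal of the chosen plan or better. Ring formation is also trivial (a six-membered carbocycle is expanded), which is better than a seven-membered cyclisation.
- Against: A4 has C7 as a carbonyl and C6 as a bare methylene. An alkylidene would have to be condensed onto C6 with geometric control, and the C7 carbonyl oxygen would then have to be removed beside a conjugated exocyclic alkene, which invites conjugate reduction or alkene migration.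
- Comparison: the steps saved at the start would be spent on oxidation-level adjustments at C6 and C7. The geometry would come from a thermodynamically controlled condensation, whereas in the chosen plan it is built in and C7 has the right oxidation level from the outset.

Alternative 3: C5–C6 is cut as an sp3–sp2 bond. The ketone A7 is traced to A8, a C3 cyclopropanol whose ether oxygen carries a (Z)-iodoalkene. In the forward direction zerovalent palladium (from Pd2(dba)3 and a bulky phosphine) would insert into C6–I, the cyclopropanol would open by beta-carbon elimination to a C5 alkylpalladium, and reductive elimination would form C5–C6.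
- In favour: the iodoalkene of A8 is of the same kind as 5 and couples with retention. C5 need not be introduced, protected and brominated, a clear gain in step economy over the chosen plan. The side chain can be complete before ring closure.
- Against: the ring would close by reductive elimination from an eight-membered palladacycle. Beta-hydride elimination of the palladium homoenolate to an enone and protodeiodination are the expected competitors, and a tertiary cyclopropanol beside quaternary C2 is hindered.
- Comparison: both plans fix the alkene geometry before ring closure and keep it (equal). The chosen plan needs no metal in the closure and is mechanistically simpler; the alternative is shorter but depends on a medium-ring organometallic closure with thinner support.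

Key step: step 17

Remark: 21 is carried as a mixture of carbinol epimers and 37 as an E/Z mixture at C2''=C3''; both mixtures converge in the following step, and the SMILES of 37 shows the E isomer.

Remark: (tributylstannyl)methanol, [(tert-butyldimethylsilyl)oxy]acetaldehyde and (2-methylprop-1-en-1-yl)magnesium bromide are taken as purchasable reagents.

## Route

Step 1
Reactants: 1 but-2-yne-1,4-diol
Product: 2 4-[(4-methoxyphenyl)methoxy]but-2-yn-1-ol
Conditions: PMBCl (1 equiv), KOH, DMSO, rt; 1 in threefold excess
Reagents that add atoms: 4-methoxybenzyl chloride, COc1ccc(CCl)cc1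
Why: Williamson mono-etherification under statistical control with an excess of the cheap diol; the hydroxyl left free is the one that will direct the hydroalumination and become the C2' oxygen.

Step 2
Reactants: 2 4-[(4-methoxyphenyl)methoxy]but-2-yn-1-ol
Product: 4 (2Z)-3-iodo-4-[(4-methoxyphenyl)methoxy]but-2-en-1-ol, via cyclic alkenylaluminate 3 (not isolated)
Conditions: NaAlH2(OCH2CH2OMe)2, THF, 0 °C; then I2, −78 → 0 °C
Reagents that add atoms: iodine, II
Why: Hydroxyl-directed trans-hydroalumination of a propargylic alcohol followed by iododealumination with retention; aluminium is held on the remote alkyne carbon (C6) in a five-membered oxaaluminacycle, so iodine ends up on C6 cis to C2' and marks the future C5 position. Low temperature should suppress loss of the propargylic ether to an allene.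

Step 3
Reactants: 4 (2Z)-3-iodo-4-[(4-methoxyphenyl)methoxy]but-2-en-1-ol
Product: 5 tert-butyl{[(2Z)-3-iodo-4-[(4-methoxyphenyl)methoxy]but-2-en-1-yl]oxy}diphenylsilane
Conditions: TBDPSCl, imidazole, CH2Cl2, 0 °C → rt
Reagents that add atoms: tert-butyl(chloro)diphenylsilane, CC(C)(C)[Si](Cl)(c1ccccc1)c1ccccc1
Why: Standard silylation of a primary allylic alcohol; the TBDPS group is chosen to last from here to step 26.

Step 4
Reactants: 5 tert-butyl{[(2Z)-3-iodo-4-[(4-methoxyphenyl)methoxy]but-2-en-1-yl]oxy}diphenylsilane; 6 (tributylstannyl)methanol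
Product: 7 (2E)-4-[(tert-butyldiphenylsilyl)oxy]-2-{[(4-methoxyphenyl)methoxy]methyl}but-2-en-1-ol (new hydroxymethyl group C5 cis to C2')
Conditions: Pd(PPh3)4 (5 mol%), 1,4-dioxane, 90 °C
Reagents that add atoms: none
Why: Stille coupling with hydroxymethyl transfer from tin; oxidative addition and reductive elimination at sp2 carbon proceed with retention, so C5 enters cis to C2'. It is run on the small fragment, where no alkene is placed for a competing Heck cyclisation.

Step 5
Reactants: 7 (2E)-4-[(tert-butyldiphenylsilyl)oxy]-2-{[(4-methoxyphenyl)methoxy]methyl}but-2-en-1-ol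
Product: 8 1-({[(2Z)-2-({[tert-butyl(dimethyl)silyl]oxy}methyl)-4-{[tert-butyl(diphenyl)silyl]oxy}but-2-en-1-yl]oxy}methyl)-4-methoxybenzene
Conditions: TBSCl, imidazole, DMF, rt
Reagents that add atoms: tert-butyl(chloro)dimethylsilane, CC(C)(C)[Si](C)(C)Cl
Why: Silylation; TBS is the temporary mask of the C5 oxygen and is removable beside TBDPS in step 15.

Step 6
Reactants: 8 1-({[(2Z)-2-({[tert-butyl(dimethyl)silyl]oxy}methyl)-4-{[tert-butyl(diphenyl)silyl]oxy}but-2-en-1-yl]oxy}methyl)-4-methoxybenzene
Product: 9 (2Z)-2-({[tert-butyl(dimethyl)silyl]oxy}methyl)-4-{[tert-butyl(diphenyl)silyl]oxy}but-2-en-1-ol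
Conditions: DDQ (1.2 equiv), CH2Cl2/pH 7 buffer, 0 °C
Reagents that add atoms: none
Why: Oxidative PMB cleavage (benzylic hydride abstraction, hydrolysis of the oxocarbenium ion); silyl ethers are inert, and the reagent is limited so that the liberated allylic alcohol is not oxidised further.

Step 7
Reactants: 9 (2Z)-2-({[tert-butyl(dimethyl)silyl]oxy}methyl)-4-{[tert-butyl(diphenyl)silyl]oxy}but-2-en-1-ol
Product: 10 {[(2E)-4-bromo-3-({[tert-butyl(dimethyl)silyl]oxy}methyl)but-2-en-1-yl]oxy}(tert-butyl)diphenylsilane (CH2Br = C7, trans to C2')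
Conditions: CBr4, PPh3, CH2Cl2, −20 → 0 °C
Reagents that add atoms: carbon tetrabromide, BrC(Br)(Br)Br
Why: Appel bromination; bromide displaces the alkoxyphosphonium group at the primary carbon by SN2, so no allylic shift and no change of geometry are expected.

Step 8
Reactants: 11 (R)-(2-methyloxiran-2-yl)methanol
Product: 13 (2S)-2-{[(4-methoxyphenyl)methoxy]methyl}-2-methyloxirane, via sodium alkoxide 12 (not isolated)
Conditions: NaH, THF/DMF, 0 °C; then PMBCl, Bu4NI (cat.), 0 °C → rt
Reagents that add atoms: 4-methoxybenzyl chloride, COc1ccc(CCl)cc1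
Why: Williamson etherification; the Payne rearrangement open to this alkoxide is degenerate and returns the same enantiomer, so the stereocentre is safe (the descriptor changes only through CIP ranking). PMB is used because it cannot migrate to the tertiary alkoxide formed in step 10.

Step 9
Reactants: 13 (2S)-2-{[(4-methoxyphenyl)methoxy]methyl}-2-methyloxirane; 14 vinylmagnesium bromide
Product: 15 (2S)-1-[(4-methoxyphenyl)methoxy]-2-methylpent-4-en-2-ol
Conditions: CuI (10 mol%), THF, −40 → 0 °C; aq. NH4Cl
Reagents that add atoms: none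
Why: Copper-catalysed Grignard opening of a 2,2-disubstituted epoxide at its unsubstituted carbon; the stereocentre is not a reacting centre, and the tertiary hydroxyl (future O1 on C2) appears together with the allyl handle.

Step 10
Reactants: 15 (2S)-1-[(4-methoxyphenyl)methoxy]-2-methylpent-4-en-2-ol; 10 {[(2E)-4-bromo-3-({[tert-butyl(dimethyl)silyl]oxy}methyl)but-2-en-1-yl]oxy}(tert-butyl)diphenylsilane
Product: 17 1-[({(2S)-2-[((2Z)-2-{[(tert-butyldimethylsilyl)oxy]methyl}-4-[(tert-butyldiphenylsilyl)oxy]but-2-en-1-yl)oxy]-2-methylpent-4-en-1-yl}oxy)methyl]-4-methoxybenzene, via sodium alkoxide 16 (not isolated)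
Conditions: NaH, THF/DMF (4:1), 0 °C; then 10, Bu4NI (cat.), 0 °C → rt
Reagents that add atoms: none
Why: Williamson etherification of a tertiary alkoxide with a primary allylic bromide forms O1–C7 by SN2 at unhindered C7 (C1' carries CH2OTBDPS and is shielded from SN2' attack), so the alkene geometry of 10 is transferred unchanged.

Step 11
Reactants: 17 1-[({(2S)-2-[((2Z)-2-{[(tert-butyldimethylsilyl)oxy]methyl}-4-[(tert-butyldiphenylsilyl)oxy]but-2-en-1-yl)oxy]-2-methylpent-4-en-1-yl}oxy)methyl]-4-methoxybenzene
Product: 18 (2S)-2-[((2Z)-2-{[(tert-butyldimethylsilyl)oxy]methyl}-4-[(tert-butyldiphenylsilyl)oxy]but-2-en-1-yl)oxy]-2-methylpent-4-en-1-ol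
Conditions: DDQ, CH2Cl2/pH 7 buffer, 0 °C
Reagents that add atoms: none
Why: Oxidative PMB removal; both silyl ethers, the tertiary allylic ether and the alkenes are stable to buffered DDQ.

Step 12
Reactants: 18 (2S)-2-[((2Z)-2-{[(tert-butyldimethylsilyl)oxy]methyl}-4-[(tert-butyldiphenylsilyl)oxy]but-2-en-1-yl)oxy]-2-methylpent-4-en-1-ol
Product: 19 (2S)-2-[((2Z)-2-{[(tert-butyldimethylsilyl)oxy]methyl}-4-[(tert-butyldiphenylsilyl)oxy]but-2-en-1-yl)oxy]-2-methylpent-4-enal
Conditions: Dess–Martin periodinane, pyridine, CH2Cl2, 0 °C → rt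
Reagents that add atoms: none
Why: Dess–Martin oxidation of a primary alcohol; the aldehyde has no alpha hydrogen and cannot epimerise or enolise.

Step 13
Reactants: 19 (2S)-2-[((2Z)-2-{[(tert-butyldimethylsilyl)oxy]methyl}-4-[(tert-butyldiphenylsilyl)oxy]but-2-en-1-yl)oxy]-2-methylpent-4-enal; 20 methylmagnesium bromide
Product: 21 (3S)-3-[((2Z)-2-{[(tert-butyldimethylsilyl)oxy]methyl}-4-[(tert-butyldiphenylsilyl)oxy]but-2-en-1-yl)oxy]-3-methylhex-5-en-2-ol (both C2 epimers)
Conditions: THF, −78 °C; aq. NH4Cl
Reagents that add atoms: none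
Why: Grignard addition to an aldehyde brings in C4; the new carbinol centre is oxidised away in the next step, so its configuration does not matter.

Step 14
Reactants: 21 (3S)-3-[((2Z)-2-{[(tert-butyldimethylsilyl)oxy]methyl}-4-[(tert-butyldiphenylsilyl)oxy]but-2-en-1-yl)oxy]-3-methylhex-5-en-2-ol
Product: 22 (3S)-3-[((2Z)-2-{[(tert-butyldimethylsilyl)oxy]methyl}-4-[(tert-butyldiphenylsilyl)oxy]but-2-en-1-yl)oxy]-3-methylhex-5-en-2-one
Conditions: Dess–Martin periodinane, pyridine, CH2Cl2, rt
Reagents that add atoms: none
Why: Dess–Martin oxidation of a secondary alcohol to the methyl ketone, whose only enolisable position is the new methyl group (C4).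

Step 15
Reactants: 22 (3S)-3-[((2Z)-2-{[(tert-butyldimethylsilyl)oxy]methyl}-4-[(tert-butyldiphenylsilyl)oxy]but-2-en-1-yl)oxy]-3-methylhex-5-en-2-one
Product: 23 (3S)-3-{[(2E)-4-[(tert-butyldiphenylsilyl)oxy]-2-(hydroxymethyl)but-2-en-1-yl]oxy}-3-methylhex-5-en-2-one
Conditions: HF·pyridine, pyridine, THF, 0 °C
Reagents that add atoms: none
Why: Buffered acidic fluoride cleaves the less hindered, more labile primary TBS ether and leaves the TBDPS ether; the ketone is inert.

Step 16
Reactants: 23 (3S)-3-{[(2E)-4-[(tert-butyldiphenylsilyl)oxy]-2-(hydroxymethyl)but-2-en-1-yl]oxy}-3-methylhex-5-en-2-one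
Product: 24 (3S)-3-{[(2Z)-2-(bromomethyl)-4-[(tert-butyldiphenylsilyl)oxy]but-2-en-1-yl]oxy}-3-methylhex-5-en-2-one (CH2Br = C5, cis to C2')
Conditions: CBr4, PPh3, CH2Cl2, −20 → 0 °C
Reagents that add atoms: carbon tetrabromide, BrC(Br)(Br)Br
Why: Appel bromination of the primary allylic alcohol by SN2 at C5, neutral enough for the ketone and the silyl ether; the bromide is used at once.

Step 17
Reactants: 24 (3S)-3-{[(2Z)-2-(bromomethyl)-4-[(tert-butyldiphenylsilyl)oxy]but-2-en-1-yl]oxy}-3-methylhex-5-en-2-one
Product: 26 (2S,6E)-6-{2-[(tert-butyldiphenylsilyl)oxy]ethylidene}-2-methyl-2-(prop-2-en-1-yl)oxepan-3-one, via lithium enolate 25 (not isolated)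
Conditions: LiN(SiMe3)2 (1.2 equiv), THF, −78 °C, slow addition of 24 (final 0.005 M); then −78 → 0 °C
Reagents that add atoms: none
Why: LiN(SiMe3)2 removes a proton from the C4 methyl group, the only enolisable position because C2 is quaternary, and the lithium enolate 25 displaces bromide from primary allylic C5 in an intramolecular SN2 reaction that forms C4–C5. The closest known reaction type is the intramolecular alkylation of ketone enolates by allylic halides used to make six- and seven-membered cyclic ketones. The oxepan-3-one closes in the 7-(enolendo)-exo-tet mode, which is allowed because the seven-atom chain lets the enolate pi lobe at C4 reach the rear of the C5–Br bond. No stereocentre is formed, and C2, having no hydrogen, cannot epimerise. C-alkylation is preferred over O-alkylation (which would give a seven-membered cyclic enol ether) because of the lithium counter-ion in THF without polar additives and the soft allylic bromide. Direct substitution is preferred over SN2' attack at C1' because C5 is primary and C1' carries the silyloxymethyl group, and the alkene geometry is untouched since no allyl cation or allyl–metal species intervenes. Cyclisation is preferred over oligomerisation through high dilution, helped by the ether oxygen and the quaternary carbon in the tether, and inverse addition keeps free ketone scarce and so suppresses aldol condensation.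

Step 18
Reactants: 26 (2S,6E)-6-{2-[(tert-butyldiphenylsilyl)oxy]ethylidene}-2-methyl-2-(prop-2-en-1-yl)oxepan-3-one
Product: 27 (2S,3R,6E)-6-{2-[(tert-butyldiphenylsilyl)oxy]ethylidene}-2-methyl-2-(prop-2-en-1-yl)oxepan-3-ol
Conditions: (S)-2-methyl-CBS-oxazaborolidine (0.3 equiv), catecholborane, toluene, −78 → −40 °C; aq. NaOH work-up
Reagents that add atoms: none
Why: Corey–Bakshi–Shibata reduction; the ketone lies between a quaternary carbon (large) and a methylene (small), and the (S)-catalyst should deliver hydride to the face that gives 3R, by analogy with acetophenone giving the (R)-alcohol with the same rank order of substituents. Catecholborane is used in place of borane so that the allyl group is not hydroborated.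

Step 19
Reactants: 27 (2S,3R,6E)-6-{2-[(tert-butyldiphenylsilyl)oxy]ethylidene}-2-methyl-2-(prop-2-en-1-yl)oxepan-3-ol
Product: 28 (2S,3R,6E)-6-{2-[(tert-butyldiphenylsilyl)oxy]ethylidene}-2-methyl-2-(prop-2-en-1-yl)oxepan-3-yl acetate
Conditions: Ac2O, DMAP, Et3N, CH2Cl2, rt
Reagents that add atoms: acetic anhydride, CC(=O)OC(C)=O
Why: DMAP-catalysed acetylation of the hindered secondary alcohol puts the first acetate of the target in place, with retention at C3.

Step 20
Reactants: 29 [(tert-butyldimethylsilyl)oxy]acetaldehyde; 30 cis-but-2-ene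
Product: 33 (2S,3R)-1-[(tert-butyldimethylsilyl)oxy]-3-methylpent-4-en-2-ol, via (Z)-crotyldiisopinocampheylborane 31 (not isolated), via borinate ester 32 (not isolated)
Conditions: KOt-Bu, n-BuLi, THF, −78 → −45 °C; (−)-Ipc2BOMe, −78 °C; BF3·OEt2; then 29, −78 °C; NaOH, H2O2, rt
Reagents that add atoms: none
Why: Brown crotylboration through a chair Zimmerman–Traxler transition state: the Z-crotyl geometry gives the syn methyl/hydroxyl pair, and the isopinocampheyl groups derived from (+)-alpha-pinene direct attack to the Si face of the aldehyde, which corresponds to 2S,3R here (C4''/C5'' of the target).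

Step 21
Reactants: 33 (2S,3R)-1-[(tert-butyldimethylsilyl)oxy]-3-methylpent-4-en-2-ol
Product: 34 (2S,3R)-3-methylpent-4-ene-1,2-diol
Conditions: camphorsulfonic acid (cat.), MeOH, rt
Reagents that add atoms: none
Why: Acid-catalysed methanolysis of a primary TBS ether; neither stereocentre is a reacting centre.

Step 22
Reactants: 34 (2S,3R)-3-methylpent-4-ene-1,2-diol
Product: 36 (2S)-2-[(2R)-but-3-en-2-yl]oxirane, via primary tosylate 35 (not isolated)
Conditions: NaH, 1-(p-toluenesulfonyl)imidazole, THF, 0 °C → rt
Reagents that add atoms: none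
Why: One-pot selective sulfonylation of the primary alkoxide followed by intramolecular Williamson closure (3-exo-tet); the C5''–O bond is never broken, so C5'' is retained. The volatile epoxide is handled in solution.

Step 23
Reactants: 28 (2S,3R,6E)-6-{2-[(tert-butyldiphenylsilyl)oxy]ethylidene}-2-methyl-2-(prop-2-en-1-yl)oxepan-3-yl acetate; 36 (2S)-2-[(2R)-but-3-en-2-yl]oxirane
Product: 37 (2S,3R,6E)-6-{2-[(tert-butyldiphenylsilyl)oxy]ethylidene}-2-methyl-2-{(2E,4R)-4-[(2S)-oxiran-2-yl]pent-2-en-1-yl}oxepan-3-yl acetate
Conditions: second-generation Grubbs catalyst RuCl2(=CHPh)(H2IMes)(PCy3) (10 mol%), 36 (4 equiv), CH2Cl2, 40 °C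
Reagents that add atoms: none
Why: Olefin cross-metathesis between an unhindered terminal alkene and an allylically branched one used in excess forms C2''=C3''. Partner 36 has no second alkene and cannot ring-close, and the trisubstituted exocyclic alkene is too hindered to take part.

Step 24
Reactants: 37 (2S,3R,6E)-6-{2-[(tert-butyldiphenylsilyl)oxy]ethylidene}-2-methyl-2-{(2E,4R)-4-[(2S)-oxiran-2-yl]pent-2-en-1-yl}oxepan-3-yl acetate
Product: 38 (2S,3R,6E)-6-{2-[(tert-butyldiphenylsilyl)oxy]ethylidene}-2-methyl-2-{(4R)-4-[(2S)-oxiran-2-yl]pentyl}oxepan-3-yl acetate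
Conditions: 2-nitrobenzenesulfonylhydrazide, Et3N, CH2Cl2, rt
Reagents that add atoms: none
Why: Diimide transfer hydrogenation; the rate falls steeply with alkene substitution, so the 1,2-disubstituted alkene should be saturated while the trisubstituted exocyclic alkene survives. The neutral conditions leave epoxide, acetate and silyl ether alone.

Step 25
Reactants: 38 (2S,3R,6E)-6-{2-[(tert-butyldiphenylsilyl)oxy]ethylidene}-2-methyl-2-{(4R)-4-[(2S)-oxiran-2-yl]pentyl}oxepan-3-yl acetate; 39 (2-methylprop-1-en-1-yl)magnesium bromide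
Product: 40 (2S,3R,6E)-6-{2-[(tert-butyldiphenylsilyl)oxy]ethylidene}-2-[(4R,5R)-5-hydroxy-4,8-dimethylnon-7-en-1-yl]-2-methyloxepan-3-yl acetate
Conditions: CuI (15 mol%), 39 (1.5 equiv), THF, −40 → −20 °C; aq. NH4Cl
Reagents that add atoms: none
Why: Copper-catalysed alkenyl Grignard opening of a terminal epoxide at its CH2 group forms C6''–C7'' and frees the C5'' hydroxyl without touching C5''. Low temperature and copper catalysis should let the opening outrun addition to the hindered C3 acetate.

Step 26
Reactants: 40 (2S,3R,6E)-6-{2-[(tert-butyldiphenylsilyl)oxy]ethylidene}-2-[(4R,5R)-5-hydroxy-4,8-dimethylnon-7-en-1-yl]-2-methyloxepan-3-yl acetate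
Product: 41 (2S,3R,6E)-6-(2-hydroxyethylidene)-2-[(4R,5R)-5-hydroxy-4,8-dimethylnon-7-en-1-yl]-2-methyloxepan-3-yl acetate
Conditions: HF·pyridine, pyridine, THF, 0 °C → rt
Reagents that add atoms: none
Why: Fluoride-mediated cleavage of the TBDPS ether under buffered conditions; the acetate has no neighbouring hydroxyl to migrate to and the alkenes are inert.

Step 27
Reactants: 41 (2S,3R,6E)-6-(2-hydroxyethylidene)-2-[(4R,5R)-5-hydroxy-4,8-dimethylnon-7-en-1-yl]-2-methyloxepan-3-yl acetate
Product: 42 (2S,3R,6E)-6-[2-(acetyloxy)ethylidene]-2-[(4R,5R)-5-hydroxy-4,8-dimethylnon-7-en-1-yl]-2-methyloxepan-3-yl acetate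
Conditions: AcCl (1.05 equiv), 2,4,6-collidine, CH2Cl2, −78 °C
Reagents that add atoms: acetyl chloride, CC(=O)Cl
Why: Kinetically selective acylation of the unhindered primary allylic hydroxyl over the secondary C5'' hydroxyl, which is flanked by a branched carbon, at low temperature with a hindered base.

## Compound list

1 | but-2-yne-1,4-diol | OCC#CCO | starting material
2 | 4-[(4-methoxyphenyl)methoxy]but-2-yn-1-ol | COc1ccc(COCC#CCO)cc1 | intermediate
3 | sodium cyclic alkenylaluminate from 2 (not isolated) | [Na+].COCCO[Al-]1(OCCOC)OCC=C1COCc1ccc(OC)cc1 | intermediate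
4 | (2Z)-3-iodo-4-[(4-methoxyphenyl)methoxy]but-2-en-1-ol | COc1ccc(COC/C(I)=C/CO)cc1 | intermediate
5 | tert-butyl{[(2Z)-3-iodo-4-[(4-methoxyphenyl)methoxy]but-2-en-1-yl]oxy}diphenylsilane | COc1ccc(COC/C(I)=C/CO[Si](c2ccccc2)(c2ccccc2)C(C)(C)C)cc1 | intermediate
6 | (tributylstannyl)methanol | OC[Sn](CCCC)(CCCC)CCCC | starting material
7 | (2E)-4-[(tert-butyldiphenylsilyl)oxy]-2-{[(4-methoxyphenyl)methoxy]methyl}but-2-en-1-ol | COc1ccc(COC/C(CO)=C/CO[Si](c2ccccc2)(c2ccccc2)C(C)(C)C)cc1 | intermediate
8 | 1-({[(2Z)-2-({[tert-butyl(dimethyl)silyl]oxy}methyl)-4-{[tert-butyl(diphenyl)silyl]oxy}but-2-en-1-yl]oxy}methyl)-4-methoxybenzene | COc1ccc(COC/C(CO[Si](C)(C)C(C)(C)C)=C/CO[Si](c2ccccc2)(c2ccccc2)C(C)(C)C)cc1 | intermediate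
9 | (2Z)-2-({[tert-butyl(dimethyl)silyl]oxy}methyl)-4-{[tert-butyl(diphenyl)silyl]oxy}but-2-en-1-ol | OC/C(CO[Si](C)(C)C(C)(C)C)=C/CO[Si](c1ccccc1)(c1ccccc1)C(C)(C)C | intermediate
10 | {[(2E)-4-bromo-3-({[tert-butyl(dimethyl)silyl]oxy}methyl)but-2-en-1-yl]oxy}(tert-butyl)diphenylsilane | BrC/C(CO[Si](C)(C)C(C)(C)C)=C/CO[Si](c1ccccc1)(c1ccccc1)C(C)(C)C | intermediate
11 | (R)-(2-methyloxiran-2-yl)methanol | OC[C@]1(C)CO1 | starting material
12 | sodium (R)-(2-methyloxiran-2-yl)methanolate (not isolated) | [Na+].[O-]C[C@]1(C)CO1 | intermediate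
13 | (2S)-2-{[(4-methoxyphenyl)methoxy]methyl}-2-methyloxirane | COc1ccc(COC[C@]2(C)CO2)cc1 | intermediate
14 | vinylmagnesium bromide | C=C[Mg]Br | starting material
15 | (2S)-1-[(4-methoxyphenyl)methoxy]-2-methylpent-4-en-2-ol | COc1ccc(COC[C@](O)(C)CC=C)cc1 | intermediate
16 | sodium alkoxide of 15 (not isolated) | [Na+].COc1ccc(COC[C@]([O-])(C)CC=C)cc1 | intermediate
17 | 1-[({(2S)-2-[((2Z)-2-{[(tert-butyldimethylsilyl)oxy]methyl}-4-[(tert-butyldiphenylsilyl)oxy]but-2-en-1-yl)oxy]-2-methylpent-4-en-1-yl}oxy)methyl]-4-methoxybenzene | COc1ccc(COC[C@](C)(CC=C)OC/C(CO[Si](C)(C)C(C)(C)C)=C/CO[Si](c2ccccc2)(c2ccccc2)C(C)(C)C)cc1 | intermediate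
18 | (2S)-2-[((2Z)-2-{[(tert-butyldimethylsilyl)oxy]methyl}-4-[(tert-butyldiphenylsilyl)oxy]but-2-en-1-yl)oxy]-2-methylpent-4-en-1-ol | OC[C@](C)(CC=C)OC/C(CO[Si](C)(C)C(C)(C)C)=C/CO[Si](c1ccccc1)(c1ccccc1)C(C)(C)C | intermediate
19 | (2S)-2-[((2Z)-2-{[(tert-butyldimethylsilyl)oxy]methyl}-4-[(tert-butyldiphenylsilyl)oxy]but-2-en-1-yl)oxy]-2-methylpent-4-enal | O=C[C@](C)(CC=C)OC/C(CO[Si](C)(C)C(C)(C)C)=C/CO[Si](c1ccccc1)(c1ccccc1)C(C)(C)C | intermediate
20 | methylmagnesium bromide | C[Mg]Br | starting material
21 | (3S)-3-[((2Z)-2-{[(tert-butyldimethylsilyl)oxy]methyl}-4-[(tert-butyldiphenylsilyl)oxy]but-2-en-1-yl)oxy]-3-methylhex-5-en-2-ol, both C2 epimers | CC(O)[C@](C)(CC=C)OC/C(CO[Si](C)(C)C(C)(C)C)=C/CO[Si](c1ccccc1)(c1ccccc1)C(C)(C)C | intermediate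
22 | (3S)-3-[((2Z)-2-{[(tert-butyldimethylsilyl)oxy]methyl}-4-[(tert-butyldiphenylsilyl)oxy]but-2-en-1-yl)oxy]-3-methylhex-5-en-2-one | CC(=O)[C@](C)(CC=C)OC/C(CO[Si](C)(C)C(C)(C)C)=C/CO[Si](c1ccccc1)(c1ccccc1)C(C)(C)C | intermediate
23 | (3S)-3-{[(2E)-4-[(tert-butyldiphenylsilyl)oxy]-2-(hydroxymethyl)but-2-en-1-yl]oxy}-3-methylhex-5-en-2-one | CC(=O)[C@](C)(CC=C)OC/C(CO)=C/CO[Si](c1ccccc1)(c1ccccc1)C(C)(C)C | intermediate
24 | (3S)-3-{[(2Z)-2-(bromomethyl)-4-[(tert-butyldiphenylsilyl)oxy]but-2-en-1-yl]oxy}-3-methylhex-5-en-2-one | CC(=O)[C@](C)(CC=C)OC/C(CBr)=C/CO[Si](c1ccccc1)(c1ccccc1)C(C)(C)C | intermediate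
25 | lithium enolate of 24 at C4 (not isolated) | [Li+].C=C([O-])[C@](C)(CC=C)OC/C(CBr)=C/CO[Si](c1ccccc1)(c1ccccc1)C(C)(C)C | intermediate
26 | (2S,6E)-6-{2-[(tert-butyldiphenylsilyl)oxy]ethylidene}-2-methyl-2-(prop-2-en-1-yl)oxepan-3-one | CC(C)(C)[Si](c1ccccc1)(c1ccccc1)OC/C=C1\CCC(=O)[C@](C)(CC=C)OC1 | intermediate
27 | (2S,3R,6E)-6-{2-[(tert-butyldiphenylsilyl)oxy]ethylidene}-2-methyl-2-(prop-2-en-1-yl)oxepan-3-ol | CC(C)(C)[Si](c1ccccc1)(c1ccccc1)OC/C=C1\CC[C@@H](O)[C@](C)(CC=C)OC1 | intermediate
28 | (2S,3R,6E)-6-{2-[(tert-butyldiphenylsilyl)oxy]ethylidene}-2-methyl-2-(prop-2-en-1-yl)oxepan-3-yl acetate | CC(C)(C)[Si](c1ccccc1)(c1ccccc1)OC/C=C1\CC[C@@H](OC(C)=O)[C@](C)(CC=C)OC1 | intermediate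
29 | [(tert-butyldimethylsilyl)oxy]acetaldehyde | CC(C)(C)[Si](C)(C)OCC=O | starting material
30 | cis-but-2-ene | C/C=C\C | starting material
31 | (Z)-but-2-en-1-yl-bis(isopinocampheyl)borane (not isolated) | C/C=C\CB([C@@H]1C[C@@H]2C[C@H]([C@H]1C)C2(C)C)[C@@H]1C[C@@H]2C[C@H]([C@H]1C)C2(C)C | intermediate
32 | bis(isopinocampheyl)borinate ester of 33 (not isolated) | C=C[C@@H](C)[C@H](OB([C@@H]1C[C@@H]2C[C@H]([C@H]1C)C2(C)C)[C@@H]1C[C@@H]2C[C@H]([C@H]1C)C2(C)C)CO[Si](C)(C)C(C)(C)C | intermediate
33 | (2S,3R)-1-[(tert-butyldimethylsilyl)oxy]-3-methylpent-4-en-2-ol | C=C[C@@H](C)[C@H](O)CO[Si](C)(C)C(C)(C)C | intermediate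
34 | (2S,3R)-3-methylpent-4-ene-1,2-diol | C=C[C@@H](C)[C@H](O)CO | intermediate
35 | (2S,3R)-2-hydroxy-3-methylpent-4-en-1-yl 4-methylbenzenesulfonate (not isolated) | C=C[C@@H](C)[C@H](O)COS(=O)(=O)c1ccc(C)cc1 | intermediate
36 | (2S)-2-[(2R)-but-3-en-2-yl]oxirane | C=C[C@@H](C)[C@H]1CO1 | intermediate
37 | (2S,3R,6E)-6-{2-[(tert-butyldiphenylsilyl)oxy]ethylidene}-2-methyl-2-{(2E,4R)-4-[(2S)-oxiran-2-yl]pent-2-en-1-yl}oxepan-3-yl acetate | CC(C)(C)[Si](c1ccccc1)(c1ccccc1)OC/C=C1\CC[C@@H](OC(C)=O)[C@](C)(C/C=C/[C@@H](C)[C@H]2CO2)OC1 | intermediate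
38 | (2S,3R,6E)-6-{2-[(tert-butyldiphenylsilyl)oxy]ethylidene}-2-methyl-2-{(4R)-4-[(2S)-oxiran-2-yl]pentyl}oxepan-3-yl acetate | CC(C)(C)[Si](c1ccccc1)(c1ccccc1)OC/C=C1\CC[C@@H](OC(C)=O)[C@](C)(CCC[C@@H](C)[C@H]2CO2)OC1 | intermediate
39 | (2-methylprop-1-en-1-yl)magnesium bromide | CC(C)=C[Mg]Br | starting material
40 | (2S,3R,6E)-6-{2-[(tert-butyldiphenylsilyl)oxy]ethylidene}-2-[(4R,5R)-5-hydroxy-4,8-dimethylnon-7-en-1-yl]-2-methyloxepan-3-yl acetate | CC(C)(C)[Si](c1ccccc1)(c1ccccc1)OC/C=C1\CC[C@@H](OC(C)=O)[C@](C)(CCC[C@@H](C)[C@H](O)CC=C(C)C)OC1 | intermediate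
41 | (2S,3R,6E)-6-(2-hydroxyethylidene)-2-[(4R,5R)-5-hydroxy-4,8-dimethylnon-7-en-1-yl]-2-methyloxepan-3-yl acetate | OC/C=C1\CC[C@@H](OC(C)=O)[C@](C)(CCC[C@@H](C)[C@H](O)CC=C(C)C)OC1 | intermediate
42 | (2S,3R,6E)-6-[2-(acetyloxy)ethylidene]-2-[(4R,5R)-5-hydroxy-4,8-dimethylnon-7-en-1-yl]-2-methyloxepan-3-yl acetate | CC(=O)OC/C=C1\CC[C@@H](OC(C)=O)[C@](C)(CCC[C@@H](C)[C@H](O)CC=C(C)C)OC1 | target

## Step count and least certain steps

Total step count: 27. Longest linear sequence: 22 steps (steps 1–7, 10–19 and 23–27); steps 8–9 and 20–22 are side branches.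

Step 17 (key step). The most likely failure is O-alkylation of the ambident enolate (closure to the seven-membered cyclic enol ether), or intermolecular alkylation and aldol condensation outrunning the slow seven-membered C-alkylation, because the enolate is hindered by the neighbouring quaternary carbon. The fallback sets out from 22 and returns at 26. Condensation of 22 with N,N-dimethylhydrazine (AcOH cat., EtOH, 70 °C) should give the N,N-dimethylhydrazone F1. HF·pyridine/pyridine then removes the TBS group to give the hydroxy hydrazone F2, and CBr4/PPh3 converts it into the bromo hydrazone F3, which is used at once. LiN(iPr)2 in THF (−78 → 0 °C, high dilution) forms the aza-enolate at the methyl group; aza-enolates alkylate on carbon only, and closure should give the cyclic hydrazone F4. Hydrolysis with aqueous oxalic acid/Et2O returns ketone 26.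

Step 4. The most likely failure is slow transfer of the sp3 hydroxymethyl group from tin, leaving time for protodeiodination or homocoupling of the alkenylpalladium intermediate. The fallback sets out from 5 and returns at 7. Carbonylation (PdCl2(PPh3)2, CO 1 atm, MeOH, Et3N, DMF, 60 °C) should give, with retention of geometry, the methyl ester F5. Reduction with (i-Bu)2AlH in CH2Cl2 at −78 °C then gives 7.

Step 10. The most likely failure is proton abstraction from the allylic bromide by the hindered, basic tertiary alkoxide (1,4-elimination to a diene) in competition with a sluggish substitution. The fallback sets out from 9, 11 and 14 and returns at 18. MnO2 (CH2Cl2) oxidises 9 to the enal F6. Epoxide 11 is opened without protection by 14 (2.2 equiv, CuI cat.) to give (2S)-2-methylpent-4-ene-1,2-diol F7. Acetalisation of F6 with F7 (PPTS, MgSO4, CH2Cl2) gives the dioxolane acetal F8 as a mixture at the acetal carbon. (i-Bu)2AlH (CH2Cl2, −78 → 0 °C) coordinates the less hindered primary oxygen, cleaves that C–O bond and delivers hydride to the acetal carbon, which leaves the ether on the tertiary oxygen and the primary hydroxyl free, that is 18.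

Step 25. The most likely failure is addition of the Grignard reagent to the C3 acetate (loss of the acetyl group) in competition with epoxide opening. The fallback sets out from 27, which has no ester, and returns at 41. Cross-metathesis of 27 with 36 under the conditions of step 23 gives the epoxy alkene F9, and diimide reduction gives the saturated epoxy alcohol F10. Opening with 39 (2.5 equiv, CuI cat.) gives the C3,C5''-diol F11. Et3SiCl/imidazole at −40 °C should silylate the C5'' hydroxyl, which is less hindered than the C3 hydroxyl beside quaternary C2, to give the triethylsilyl ether F12. Ac2O/DMAP then acetylates C3 to give F13, and HF·pyridine removes both silyl groups to return 41.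

Step 27. The most likely failure is incomplete discrimination between the primary allylic and the secondary C5'' hydroxyl, giving over-acetylation. The fallback sets out from 40 and returns at 42. 4-Methoxybenzyl trichloroacetimidate with La(OTf)3 (cat.) in toluene protects the C5'' hydroxyl as the PMB ether F14. HF·pyridine frees the primary alcohol F15, Ac2O/pyridine gives the diacetate F16, and DDQ (CH2Cl2/pH 7 buffer) removes the PMB group to give 42.

## Further compounds

F1 | step 17 | (E)-N,N-dimethylhydrazone of 22 | C/C(=N\N(C)C)[C@](C)(CC=C)OC/C(CO[Si](C)(C)C(C)(C)C)=C/CO[Si](c1ccccc1)(c1ccccc1)C(C)(C)C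
F2 | step 17 | N,N-dimethylhydrazone of 23 | C/C(=N\N(C)C)[C@](C)(CC=C)OC/C(CO)=C/CO[Si](c1ccccc1)(c1ccccc1)C(C)(C)C
F3 | step 17 | N,N-dimethylhydrazone of 24 | C/C(=N\N(C)C)[C@](C)(CC=C)OC/C(CBr)=C/CO[Si](c1ccccc1)(c1ccccc1)C(C)(C)C
F4 | step 17 | N,N-dimethylhydrazone of 26 (C=N geometry not defined) | CC(C)(C)[Si](c1ccccc1)(c1ccccc1)OC/C=C1\CCC(=NN(C)C)[C@](C)(CC=C)OC1
F5 | step 4 | methyl (2Z)-4-[(tert-butyldiphenylsilyl)oxy]-2-{[(4-methoxyphenyl)methoxy]methyl}but-2-enoate | COc1ccc(COC/C(C(=O)OC)=C/CO[Si](c2ccccc2)(c2ccccc2)C(C)(C)C)cc1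
F6 | step 10 | (2E)-2-({[tert-butyl(dimethyl)silyl]oxy}methyl)-4-{[tert-butyl(diphenyl)silyl]oxy}but-2-enal | O=C/C(CO[Si](C)(C)C(C)(C)C)=C/CO[Si](c1ccccc1)(c1ccccc1)C(C)(C)C
F7 | step 10 | (2S)-2-methylpent-4-ene-1,2-diol | OC[C@](O)(C)CC=C
F8 | step 10 | (4S)-4-methyl-4-(prop-2-en-1-yl)-1,3-dioxolane acetal of F6 (both acetal epimers) | C=CC[C@@]1(C)COC(O1)/C(CO[Si](C)(C)C(C)(C)C)=C/CO[Si](c2ccccc2)(c2ccccc2)C(C)(C)C
F9 | step 25 | (2S,3R,6E)-6-{2-[(tert-butyldiphenylsilyl)oxy]ethylidene}-2-methyl-2-{(2E,4R)-4-[(2S)-oxiran-2-yl]pent-2-en-1-yl}oxepan-3-ol | CC(C)(C)[Si](c1ccccc1)(c1ccccc1)OC/C=C1\CC[C@@H](O)[C@](C)(C/C=C/[C@@H](C)[C@H]2CO2)OC1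
F10 | step 25 | (2S,3R,6E)-6-{2-[(tert-butyldiphenylsilyl)oxy]ethylidene}-2-methyl-2-{(4R)-4-[(2S)-oxiran-2-yl]pentyl}oxepan-3-ol | CC(C)(C)[Si](c1ccccc1)(c1ccccc1)OC/C=C1\CC[C@@H](O)[C@](C)(CCC[C@@H](C)[C@H]2CO2)OC1
F11 | step 25 | (2S,3R,6E)-6-{2-[(tert-butyldiphenylsilyl)oxy]ethylidene}-2-[(4R,5R)-5-hydroxy-4,8-dimethylnon-7-en-1-yl]-2-methyloxepan-3-ol | CC(C)(C)[Si](c1ccccc1)(c1ccccc1)OC/C=C1\CC[C@@H](O)[C@](C)(CCC[C@@H](C)[C@H](O)CC=C(C)C)OC1
F12 | step 25 | C5''-O-triethylsilyl ether of F11 | CC(C)(C)[Si](c1ccccc1)(c1ccccc1)OC/C=C1\CC[C@@H](O)[C@](C)(CCC[C@@H](C)[C@H](O[Si](CC)(CC)CC)CC=C(C)C)OC1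
F13 | step 25 | C3 acetate of F12 | CC(C)(C)[Si](c1ccccc1)(c1ccccc1)OC/C=C1\CC[C@@H](OC(C)=O)[C@](C)(CCC[C@@H](C)[C@H](O[Si](CC)(CC)CC)CC=C(C)C)OC1
F14 | step 27 | C5''-O-(4-methoxybenzyl) ether of 40 | CC(C)(C)[Si](c1ccccc1)(c1ccccc1)OC/C=C1\CC[C@@H](OC(C)=O)[C@](C)(CCC[C@@H](C)[C@H](OCc2ccc(OC)cc2)CC=C(C)C)OC1
F15 | step 27 | C5''-O-(4-methoxybenzyl) ether of 41 | OC/C=C1\CC[C@@H](OC(C)=O)[C@](C)(CCC[C@@H](C)[C@H](OCc2ccc(OC)cc2)CC=C(C)C)OC1
F16 | step 27 | C5''-O-(4-methoxybenzyl) ether of 42 | CC(=O)OC/C=C1\CC[C@@H](OC(C)=O)[C@](C)(CCC[C@@H](C)[C@H](OCc2ccc(OC)cc2)CC=C(C)C)OC1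
A1 | alternative 1 | 6-vinyl-2,3,4,7-tetrahydrooxepine with C3 acetate and C5'' silyl ether (product of the enyne metathesis) | C=CC1=CC[C@@H](OC(C)=O)[C@](C)(CCC[C@@H](C)[C@H](O[Si](C)(C)C(C)(C)C)CC=C(C)C)OC1
A2 | alternative 1 | acyclic enyne with C3 allyl group and O1 propargyl ether | C=CC[C@@H](OC(C)=O)[C@](C)(CCC[C@@H](C)[C@H](O[Si](C)(C)C(C)(C)C)CC=C(C)C)OCC#C
A3 | alternative 1 | allylic alcohol from 1,4-hydroboration and oxidation of A1 | OC/C=C1\CC[C@@H](OC(C)=O)[C@](C)(CCC[C@@H](C)[C@H](O[Si](C)(C)C(C)(C)C)CC=C(C)C)OC1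
A4 | alternative 2 | 7-allyl-7-methyl-6-(tert-butyldimethylsilyloxy)oxepan-2-one (product of the Baeyer–Villiger step) | O=C1CCC[C@@H](O[Si](C)(C)C(C)(C)C)[C@](C)(CC=C)O1
A5 | alternative 2 | (2S,3R)-2-allyl-3-(tert-butyldimethylsilyloxy)-2-methylcyclohexan-1-one | O=C1CCC[C@@H](O[Si](C)(C)C(C)(C)C)[C@]1(C)CC=C
A6 | alternative 2 | 2-allyl-2-methylcyclohexane-1,3-dione | C=CCC1(C)C(=O)CCCC1=O
A7 | alternative 3 | 6-alkylidene oxepan-3-one with the full side chain (product of the palladium step) | CC(C)(C)[Si](c1ccccc1)(c1ccccc1)OC/C=C1\CCC(=O)[C@](C)(CCC[C@@H](C)[C@H](OCc2ccc(OC)cc2)CC=C(C)C)OC1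
A8 | alternative 3 | C3 cyclopropanol with O1-linked (Z)-iodoalkene | OC1(CC1)[C@](C)(CCC[C@@H](C)[C@H](OCc2ccc(OC)cc2)CC=C(C)C)OC/C(I)=C/CO[Si](c3ccccc3)(c3ccccc3)C(C)(C)C
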